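An eremophilane: a cis-fused decalin whose quaternary C5 lies para to the C2 ketone of ring A. Ring A is therefore traced back to a 4,4-disubstituted cyclohexa-2,5-dienone whose enone arms C1=C10 and C3=C4 are enantiotopic, and ring B to a four-carbon tether on C5 that ends in the C9 aldehyde. One carbene-catalysed intramolecular Stetter reaction joins C9 to C10, closes ring B, picks one arm and so fixes C5 and C10 with the cis ring fusion. The precursor is 4-methyl-4-(4-oxobutyl)cyclohexa-2,5-dien-1-one; the untouched C3=C4 enone and the new C9 ketone then carry the remaining four stereocentres.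

Key step: step 6

Convention: all bicyclic compounds carry the atom numbering of the target (ring A: C1 to C5 and C10, ketone at C2; ring B: C5 to C10); β is the face of the C5 methyl group, α the opposite face.
Assumption: the triazolylidene is taken to select the enone arm in the same sense as with oxygen-tethered dienone aldehydes; if the first run gives the mirror-image enedione, the commercially available antipode of the triazolium salt is used.

Step 1
Reactants: 1 3-ethoxycyclohex-2-en-1-one; 2 5-bromopent-1-ene
Product: 3 3-ethoxy-6-(pent-4-en-1-yl)cyclohex-2-en-1-one (racemic)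
Conditions: LiN(iPr)2, THF, −78 °C; then 2, DMPU, −78 → 23 °C
Reagents that add atoms: none
Why: Stork–Danheiser-type α′-alkylation, in which kinetic deprotonation of the vinylogous ester at C6 gives a cross-conjugated lithium enolate that the primary bromide alkylates, DMPU raising the reactivity of the enolate.

Step 2
Reactants: 3 3-ethoxy-6-(pent-4-en-1-yl)cyclohex-2-en-1-one
Product: 4 3-ethoxy-6-methyl-6-(pent-4-en-1-yl)cyclohex-2-en-1-one (racemic)
Conditions: LiN(iPr)2, THF, −78 °C; then MeI, −78 → 0 °C
Reagents that add atoms: iodomethane, CI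
Why: A second kinetic α′-enolate alkylation with the small and very reactive iodomethane builds the quaternary carbon (the later C5), whose configuration is of no consequence because this centre becomes prochiral in dienone 7.

Step 3
Reactants: 4 3-ethoxy-6-methyl-6-(pent-4-en-1-yl)cyclohex-2-en-1-one
Product: 6 4-methyl-4-(pent-4-en-1-yl)cyclohex-2-en-1-one, via allylic alcohol 5 (not isolated)
Conditions: LiAlH4, Et2O, 0 °C; then 2 M HCl, THF, 23 °C
Reagents that add atoms: water, O
Why: Stork–Danheiser carbonyl transposition, in which 1,2-reduction of the vinylogous ester gives allylic alcohol 5 and aqueous acid then expels water and ethanol through the oxocarbenium ion to leave the 4,4-disubstituted cyclohexenone.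

Step 4
Reactants: 6 4-methyl-4-(pent-4-en-1-yl)cyclohex-2-en-1-one
Product: 7 4-methyl-4-(pent-4-en-1-yl)cyclohexa-2,5-dien-1-one
Conditions: DDQ, 1,4-dioxane, 100 °C
Reagents that add atoms: none
Why: α′,β′-Dehydrogenation of a 4,4-dialkylcyclohexenone by DDQ (hydride abstraction from the dienol) is an established way to cross-conjugated dienones, and the isolated terminal alkene is inert to the quinone.

Step 5
Reactants: 7 4-methyl-4-(pent-4-en-1-yl)cyclohexa-2,5-dien-1-one
Product: 9 4-methyl-4-(4-oxobutyl)cyclohexa-2,5-dien-1-one, via diol 8 (not isolated)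
Conditions: OsO4 (2 mol%), NaIO4, 2,6-lutidine, 1,4-dioxane/H2O, 23 °C
Reagents that add atoms: osmium tetroxide, O=[Os](=O)(=O)=O; sodium periodate (stoichiometric oxygen source), [Na+].[O-]I(=O)(=O)=O
Why: Lemieux–Johnson cleavage, in which OsO4 dihydroxylates the electron-rich monosubstituted alkene far faster than the electron-poor dienone double bonds next to the quaternary carbon and NaIO4 cleaves diol 8 and reoxidises osmium, so the sensitive aldehyde is unveiled only immediately before the key step.

Step 6
Reactants: 9 4-methyl-4-(4-oxobutyl)cyclohexa-2,5-dien-1-one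
Product: 10 5β-methyl-10β-H-decal-3-ene-2,9-dione (cis-fused enedione)
Conditions: (5aS,10bR)-2-(pentafluorophenyl)-5a,10b-dihydro-4H,6H-indeno[2,1-b][1,2,4]triazolo[4,3-d][1,4]oxazin-2-ium tetrafluoroborate (20 mol%), KN(SiMe3)2 (18 mol%), toluene, 23 °C
Reagents that add atoms: none
Why: The triazolylidene set free by KN(SiMe3)2 adds to the C9 aldehyde, proton transfer gives the Breslow intermediate, its nucleophilic C9 adds to C10 (the β-carbon of one enone arm), and proton transfer with loss of the carbene returns the C9 ketone. The closest known reaction type is the enantioselective intramolecular Stetter desymmetrisation of 4,4-disubstituted cyclohexadienones that carry a tethered aldehyde, extended here from five-membered closures to an all-carbon six-membered one. Ring B closes in the 6-exo-trig mode. C10 is controlled by the tether, which is anchored on C5 and reaches C10 only from its own face, so the ring fusion must be cis; C5 is controlled by the chiral carbene, which decides which of the two enantiotopic arms is attacked. The step needs enantiotopic-arm selectivity and chemoselectivity for acyl-anion addition over enolisation of the aldehyde (aldol reaction or 5-exo Michael addition through C8); the first should be secured by the rigid aminoindanol backbone of the catalyst, the second by the weakly basic, electron-poor N-pentafluorophenyl carbene, the substoichiometric base and the gem-disubstituted C5 that favours cyclisation.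

Step 7
Reactants: 10 5β-methyl-10β-H-decal-3-ene-2,9-dione
Product: 11 4β,5β-dimethyl-10β-H-decalin-2,9-dione
Conditions: Me2CuLi (from MeLi and CuI), Et2O, −78 → −40 °C; then aq. NH4Cl
Reagents that add atoms: lithium dimethylcuprate, [Li+].C[Cu-]C
Why: Cuprate conjugate addition to the remaining C3=C4 enone is much faster than 1,2-addition to the saturated C9 ketone, and axial attack on the ring A half-chair with the C5–C6 bond pseudoaxial occurs anti to that bond on the convex β face (the α face meets C9 in a syn-axial position), so the new C4 methyl group should be cis to the C5 methyl group.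

Step 8
Reactants: 11 4β,5β-dimethyl-10β-H-decalin-2,9-dione
Product: 12 2,2-ethylenedioxy-4β,5β-dimethyl-10β-H-decalin-9-one
Conditions: Me3SiOCH2CH2OSiMe3, Me3SiOTf (5 mol%), CH2Cl2, −78 → −40 °C; then pyridine
Reagents that add atoms: 1,2-bis(trimethylsilyloxy)ethane, C[Si](C)(C)OCCO[Si](C)(C)C
Why: Silyl-transfer ketalisation under kinetic control at low temperature should select the unhindered C2 cyclohexanone over the C9 ketone, which is flanked by the ring-fusion methine C10 and lies 1,3 to the quaternary C5, and the cold, weakly acidic medium should leave the epimerisable C10 untouched.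

Step 9
Reactants: 12 2,2-ethylenedioxy-4β,5β-dimethyl-10β-H-decalin-9-one
Product: 14 2,2-ethylenedioxy-4β,5β-dimethyl-10β-H-decal-7-en-9-one, via silyl enol ether 13 (not isolated)
Conditions: LiN(iPr)2, Me3SiCl, THF, −78 °C; then Pd(OAc)2, MeCN, 23 °C
Reagents that add atoms: none
Why: Saegusa–Ito oxidation, in which kinetic deprotonation of the C9 ketone occurs at the C8 methylene and not at the hindered C10 methine and Pd(OAc)2 turns silyl enol ether 13 into the C7=C8 enone by β-hydride elimination from the palladium enolate, so C10 is not touched.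

Step 10
Reactants: 14 2,2-ethylenedioxy-4β,5β-dimethyl-10β-H-decal-7-en-9-one
Product: 15 2,2-ethylenedioxy-4β,5β-dimethyl-10β-H-decal-7-en-9α-ol
Conditions: NaBH4, CeCl3·7H2O, MeOH, −78 °C
Reagents that add atoms: none
Why: Luche reduction gives clean 1,2-reduction, and hydride should arrive on the convex β face because the α face of C9 is covered by ring A (C4 or C1 sits syn-axial in either half-chair of ring B), which makes the new C9 hydroxyl α.

Step 11
Reactants: 15 2,2-ethylenedioxy-4β,5β-dimethyl-10β-H-decal-7-en-9α-ol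
Product: 16 7α,8α-epoxy-2,2-ethylenedioxy-4β,5β-dimethyl-10β-H-decalin-9α-ol
Conditions: VO(acac)2 (5 mol%), t-BuOOH, CH2Cl2, 0 → 23 °C
Reagents that add atoms: tert-butyl hydroperoxide, CC(C)(C)OO
Why: Hydroxyl-directed epoxidation, in which the vanadium alkoxide of the allylic alcohol delivers the peroxide oxygen intramolecularly to the face of the C9 hydroxyl and so gives the 7α,8α-epoxide, the undirected reaction being far slower.

Step 12
Reactants: 16 7α,8α-epoxy-2,2-ethylenedioxy-4β,5β-dimethyl-10β-H-decalin-9α-ol; 17 isopropenylmagnesium bromide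
Product: 18 2,2-ethylenedioxy-7β-isopropenyl-4β,5β-dimethyl-10β-H-decalin-8α,9α-diol
Conditions: 17 (4 equiv), CuI (20 mol%), THF, −30 → 0 °C; then aq. NH4Cl
Reagents that add atoms: none
Why: Copper-catalysed Grignard opening of the epoxide by SN2 attack with inversion, in which trans-diaxial opening at C7 (the carbon remote from the inductively deactivating C9 alkoxide) places the isopropenyl group β on C7 and leaves the C8 oxygen α, so C7 and C8 follow stereospecifically from the epoxide.

Step 13
Reactants: 18 2,2-ethylenedioxy-7β-isopropenyl-4β,5β-dimethyl-10β-H-decalin-8α,9α-diol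
Product: 19 2,2-ethylenedioxy-7β-isopropenyl-4β,5β-dimethyl-8α-(triethylsilyloxy)-10β-H-decalin-9α-ol
Conditions: Et3SiCl (1.1 equiv), imidazole, CH2Cl2, −20 → 0 °C
Reagents that add atoms: chlorotriethylsilane, CC[Si](Cl)(CC)CC
Why: Selective silylation, since the equatorial C8 hydroxyl is far more accessible than the axial C9 hydroxyl (flanked by the ring fusion and syn-axial to C4), so one equivalent of silyl chloride should protect C8 only.

Step 14
Reactants: 19 2,2-ethylenedioxy-7β-isopropenyl-4β,5β-dimethyl-8α-(triethylsilyloxy)-10β-H-decalin-9α-ol; 20 tiglic acid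
Product: 22 2,2-ethylenedioxy-7β-isopropenyl-4β,5β-dimethyl-8α-(triethylsilyloxy)-10β-H-decalin-9α-yl (E)-2-methylbut-2-enoate, via mixed anhydride 21 (not isolated)
Conditions: 20, 2,4,6-trichlorobenzoyl chloride, Et3N, toluene, 23 °C; then 19, DMAP, toluene, 60 °C
Reagents that add atoms: none
Why: Yamaguchi esterification through mixed anhydride 21 and the acylpyridinium ion should acylate the hindered C9 hydroxyl with retention of the E geometry, and because C8 is blocked as a silyl ether no acyl migration can put the tiglate on the wrong oxygen.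

Step 15
Reactants: 22 2,2-ethylenedioxy-7β-isopropenyl-4β,5β-dimethyl-8α-(triethylsilyloxy)-10β-H-decalin-9α-yl (E)-2-methylbut-2-enoate
Product: 23 8α-hydroxy-7β-isopropenyl-4β,5β-dimethyl-2-oxo-10β-H-decalin-9α-yl (E)-2-methylbut-2-enoate
Conditions: 1 M HCl, THF, 23 °C
Reagents that add atoms: water, O
Why: Acid hydrolysis cleaves the triethylsilyl ether and the dioxolane in one operation, while the ester, the isopropenyl group and the stereocentres (none of them α to the freed C2 ketone) should persist in dilute acid at ambient temperature.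

Step 16
Reactants: 23 8α-hydroxy-7β-isopropenyl-4β,5β-dimethyl-2-oxo-10β-H-decalin-9α-yl (E)-2-methylbut-2-enoate
Product: 24 8α-acetoxy-7β-isopropenyl-4β,5β-dimethyl-2-oxo-10β-H-decalin-9α-yl (E)-2-methylbut-2-enoate (target)
Conditions: Ac2O, pyridine, DMAP (cat.), CH2Cl2, 0 → 23 °C
Reagents that add atoms: acetic anhydride, CC(=O)OC(C)=O
Why: DMAP-catalysed acetylation of the unhindered equatorial C8 hydroxyl is fast, so the neighbouring tiglate should have no time to migrate, and it completes the target.

Compound list
1 | 3-ethoxycyclohex-2-en-1-one | CCOC1=CC(=O)CCC1 | starting material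
2 | 5-bromopent-1-ene | BrCCCC=C | starting material
3 | 3-ethoxy-6-(pent-4-en-1-yl)cyclohex-2-en-1-one (racemic) | CCOC1=CC(=O)C(CCCC=C)CC1 | intermediate
4 | 3-ethoxy-6-methyl-6-(pent-4-en-1-yl)cyclohex-2-en-1-one (racemic) | CCOC1=CC(=O)C(C)(CCCC=C)CC1 | intermediate
5 | 3-ethoxy-6-methyl-6-(pent-4-en-1-yl)cyclohex-2-en-1-ol (diastereomer mixture, not isolated) | CCOC1=CC(O)C(C)(CCCC=C)CC1 | intermediate
6 | 4-methyl-4-(pent-4-en-1-yl)cyclohex-2-en-1-one (racemic) | CC1(CCCC=C)C=CC(=O)CC1 | intermediate
7 | 4-methyl-4-(pent-4-en-1-yl)cyclohexa-2,5-dien-1-one (achiral, prochiral at C4 of the ring) | CC1(CCCC=C)C=CC(=O)C=C1 | intermediate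
8 | 4-(4,5-dihydroxypentyl)-4-methylcyclohexa-2,5-dien-1-one (racemic, not isolated) | CC1(CCCC(O)CO)C=CC(=O)C=C1 | intermediate
9 | 4-methyl-4-(4-oxobutyl)cyclohexa-2,5-dien-1-one | CC1(CCCC=O)C=CC(=O)C=C1 | intermediate
10 | (5R,10S)-5β-methyl-10β-H-decal-3-ene-2,9-dione, cis-fused; systematic: (4aR,8aS)-4a-methyl-3,4,4a,8a-tetrahydronaphthalene-1,7(2H,8H)-dione | C1C[C@@]2(C)[C@H](CC(=O)C=C2)C(=O)C1 | intermediate
11 | (4S,5R,10S)-4β,5β-dimethyl-10β-H-decalin-2,9-dione, cis-fused | C1C[C@@]2(C)[C@H](CC(=O)C[C@@H]2C)C(=O)C1 | intermediate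
12 | 2,2-ethylenedioxy-4β,5β-dimethyl-10β-H-decalin-9-one (C2 dioxolane of 11) | C1C[C@@]2(C)[C@H](CC3(OCCO3)C[C@@H]2C)C(=O)C1 | intermediate
13 | 2,2-ethylenedioxy-4β,5β-dimethyl-9-(trimethylsilyloxy)-10β-H-decal-8-ene (not isolated) | C1C[C@@]2(C)[C@H](CC3(OCCO3)C[C@@H]2C)C(O[Si](C)(C)C)=C1 | intermediate
14 | 2,2-ethylenedioxy-4β,5β-dimethyl-10β-H-decal-7-en-9-one | C1C[C@@]2(C)[C@H](CC3(OCCO3)C[C@@H]2C)C(=O)C=1 | intermediate
15 | 2,2-ethylenedioxy-4β,5β-dimethyl-10β-H-decal-7-en-9α-ol | C1C[C@@]2(C)[C@H](CC3(OCCO3)C[C@@H]2C)[C@H](O)C=1 | intermediate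
16 | 7α,8α-epoxy-2,2-ethylenedioxy-4β,5β-dimethyl-10β-H-decalin-9α-ol | [C@@H]14C[C@@]2(C)[C@H](CC3(OCCO3)C[C@@H]2C)[C@H](O)[C@@H]1O4 | intermediate
17 | isopropenylmagnesium bromide | C=C(C)[Mg]Br | starting material
18 | 2,2-ethylenedioxy-7β-isopropenyl-4β,5β-dimethyl-10β-H-decalin-8α,9α-diol | C=C(C)[C@H]1C[C@@]2(C)[C@H](CC3(OCCO3)C[C@@H]2C)[C@H](O)[C@@H]1O | intermediate
19 | 2,2-ethylenedioxy-7β-isopropenyl-4β,5β-dimethyl-8α-(triethylsilyloxy)-10β-H-decalin-9α-ol | C=C(C)[C@H]1C[C@@]2(C)[C@H](CC3(OCCO3)C[C@@H]2C)[C@H](O)[C@@H]1O[Si](CC)(CC)CC | intermediate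
20 | tiglic acid, (E)-2-methylbut-2-enoic acid | C/C=C(\C)C(=O)O | starting material
21 | (E)-2-methylbut-2-enoic 2,4,6-trichlorobenzoic anhydride (not isolated) | C/C=C(\C)C(=O)OC(=O)c1c(Cl)cc(Cl)cc1Cl | intermediate
22 | 2,2-ethylenedioxy-7β-isopropenyl-4β,5β-dimethyl-8α-(triethylsilyloxy)-10β-H-decalin-9α-yl (E)-2-methylbut-2-enoate | C=C(C)[C@H]1C[C@@]2(C)[C@H](CC3(OCCO3)C[C@@H]2C)[C@H](OC(=O)/C(C)=C/C)[C@@H]1O[Si](CC)(CC)CC | intermediate
23 | 8α-hydroxy-7β-isopropenyl-4β,5β-dimethyl-2-oxo-10β-H-decalin-9α-yl (E)-2-methylbut-2-enoate | C=C(C)[C@H]1C[C@@]2(C)[C@H](CC(=O)C[C@@H]2C)[C@H](OC(=O)/C(C)=C/C)[C@@H]1O | intermediate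
24 | 8α-acetoxy-7β-isopropenyl-4β,5β-dimethyl-2-oxo-10β-H-decalin-9α-yl (E)-2-methylbut-2-enoate, (4S,5R,7R,8R,9S,10S); systematic: (1S,2R,3R,4aR,5S,8aS)-2-acetoxy-4a,5-dimethyl-7-oxo-3-(prop-1-en-2-yl)decahydronaphthalen-1-yl (E)-2-methylbut-2-enoate | C=C(C)[C@H]1C[C@@]2(C)[C@H](CC(=O)C[C@@H]2C)[C@H](OC(=O)/C(C)=C/C)[C@@H]1OC(C)=O | target

Total step count: 16. Longest linear sequence: 16 steps (1 → 24; compounds 2, 17 and 20 are purchased).

Steps most likely to fail

Step 6. The six-membered, all-carbon closure is slower than the five-membered closures for which this desymmetrisation is established, so enolisation of the aldehyde (aldol reaction or Michael addition through C8) or imperfect arm selection may take over. The fallback sets out from 9 and comes back at 10, and it replaces the acyl anion equivalent by a nitronate. Aldehyde 9 is reduced chemoselectively with NaBH(OAc)3 to 4-(4-hydroxybutyl)-4-methylcyclohexa-2,5-dien-1-one F1. This is converted with I2, PPh3 and imidazole into 4-(4-iodobutyl)-4-methylcyclohexa-2,5-dien-1-one F2, and with NaNO2 in DMSO (Kornblum substitution) into 4-methyl-4-(4-nitrobutyl)cyclohexa-2,5-dien-1-one F3. A quinine- or quinidine-derived bifunctional thiourea, the pseudoenantiomer being chosen for the (5R,10S) product, then mediates the desymmetrising intramolecular nitro-Michael addition (C9 nitronate onto C10, 6-exo-trig, cis fusion again enforced by the tether) to 9-nitro-5β-methyl-10β-H-decal-3-en-2-one F4. A Nef reaction (TiCl3, aqueous NH4OAc) turns the secondary nitro group into the C9 ketone of 10.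

Step 12. The isopropenyl group must enter at C7 syn-axial to the C5 methyl group, so the opening may be slow and give way to attack at C8 or to bromohydrin formation by the magnesium halide.

Step 14. The axial C9 hydroxyl is hindered, so acylation by the conjugated and therefore sluggish tigloyl donor may stall, and forcing conditions invite silyl migration from O8 to O9. The fallback sets out from 19 and comes back at 22, and it builds the unsaturated ester on the oxygen. Steglich esterification of 19 with the more reactive saturated acid 2-(diethoxyphosphoryl)propanoic acid (DCC, DMAP) gives 2,2-ethylenedioxy-7β-isopropenyl-4β,5β-dimethyl-8α-(triethylsilyloxy)-10β-H-decalin-9α-yl 2-(diethoxyphosphoryl)propanoate F5. A Horner–Wadsworth–Emmons reaction with acetaldehyde (LiCl, DBU, MeCN) then forms the E-configured 2-methylbut-2-enoate, which is 22.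

Further compounds
F1 | step 6 | 4-(4-hydroxybutyl)-4-methylcyclohexa-2,5-dien-1-one | CC1(CCCCO)C=CC(=O)C=C1
F2 | step 6 | 4-(4-iodobutyl)-4-methylcyclohexa-2,5-dien-1-one | CC1(CCCCI)C=CC(=O)C=C1
F3 | step 6 | 4-methyl-4-(4-nitrobutyl)cyclohexa-2,5-dien-1-one | CC1(CCCC[N+](=O)[O-])C=CC(=O)C=C1
F4 | step 6 | 9-nitro-5β-methyl-10β-H-decal-3-en-2-one (cis-fused, mixture of C9 epimers) | C1C[C@@]2(C)[C@H](CC(=O)C=C2)C([N+](=O)[O-])C1
F5 | step 14 | 2,2-ethylenedioxy-7β-isopropenyl-4β,5β-dimethyl-8α-(triethylsilyloxy)-10β-H-decalin-9α-yl 2-(diethoxyphosphoryl)propanoate | C=C(C)[C@H]1C[C@@]2(C)[C@H](CC3(OCCO3)C[C@@H]2C)[C@H](OC(=O)C(C)P(=O)(OCC)OCC)[C@@H]1O[Si](CC)(CC)CC
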